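**Retrosynthetic overview**
1. The last bonds are cut by global acidolysis (five MOM ethers, one tert-butyl ester). Before that, a Heck C–C coupling joins the aryl carbon para to the diaryl-ether oxygen to the acrylate of protected (R)-3-(3,4-dihydroxyphenyl)lactic acid, whose stereocentre comes from the chiral pool and is never touched.
2. Feature and key disconnection: the 6,7-dihydroxycoumarin is a caffeic acid whose carboxylate oxygen O1 is bonded to ring carbon C8a (para to the C6 hydroxyl), with the diaryl-ether oxygen on C3 as the α-substituent of the acrylic acid. The O1–C8a bond is cut back to the α-aryloxy caffeic acid 12, closed by o-quinone lactonisation under E/Z photoequilibration.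
3. Ring order: the three benzene rings are bought; the pyranone is the only ring made, in step 8.
4. Acid 12 comes from aldol addition/dehydration of aryloxyacetate 6 with silylated protocatechualdehyde 8. Ester 6 comes from 4-bromo-2-hydroxybenzaldehyde by MOM protection, Baeyer–Villiger oxidation and O-alkylation with methyl bromoacetate.
5. The phenol ortho to the diaryl-ether oxygen stays a MOM ether through the key step. Free, it would lactonise with the acid to a 1,4-benzodioxin-2-one or add to the quinone (5-exo at the α-carbon).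

Key step: step 8

Remark on geometry: the dehydration in step 6 is expected to give mainly the Z acrylate (carboxyl trans to the catechol ring). Compounds 11 and 12 are drawn as Z; any E isomer is carried along, because step 8 equilibrates the two.

**Route**

Step 1
Reactants: 1 4-bromo-2-hydroxybenzaldehyde
Product: 2 4-bromo-2-(methoxymethoxy)benzaldehyde
Conditions: MOMCl (1.3 equiv), i-Pr2NEt (1.6 equiv), CH2Cl2, 0 °C → rt
Reagents that add atoms: chloromethyl methyl ether (MOMCl), COCCl
Why: Williamson-type O-alkylation of the salicyl phenol with the chloromethyl ether masks the oxygen that ends up ortho to the diaryl ether, so that it stays protected through the key step.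

Step 2
Reactants: 2 4-bromo-2-(methoxymethoxy)benzaldehyde
Product: 4 4-bromo-2-(methoxymethoxy)phenol, via aryl formate 3 (not isolated)
Conditions: mCPBA (1.4 equiv), CH2Cl2, 0 °C → rt; then K2CO3 (cat.), MeOH, rt
Reagents that add atoms: meta-chloroperoxybenzoic acid (mCPBA), OOC(=O)c1cccc(Cl)c1
Why: Baeyer–Villiger (Dakin-type) oxidation of an ortho-alkoxybenzaldehyde proceeds with aryl migration to the formate, which mild methanolysis cleaves to the phenol para to bromine without touching the MOM ether.

Step 3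
Reactants: 4 4-bromo-2-(methoxymethoxy)phenol; 5 methyl bromoacetate
Product: 6 methyl 2-[4-bromo-2-(methoxymethoxy)phenoxy]acetate
Conditions: K2CO3 (1.5 equiv), acetone, 55 °C
Reagents that add atoms: none
Why: Williamson ether synthesis of the phenoxide with the activated primary α-bromo ester gives the aryloxyacetate, and with no free ortho-phenol present lactonisation to a benzodioxinone cannot compete.

Step 4
Reactants: 7 3,4-dihydroxybenzaldehyde
Product: 8 3,4-bis[(tert-butyldimethylsilyl)oxy]benzaldehyde
Conditions: TBSCl (2.3 equiv), imidazole (4 equiv), DMF, rt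
Reagents that add atoms: tert-butyldimethylsilyl chloride (TBSCl), CC(C)(C)[Si](C)(C)Cl
Why: standard silylation of both phenols gives an enolate-compatible aldehyde whose aryl silyl ethers can later be cleaved by hydroxide while the MOM ether stays.

Step 5
Reactants: 6 methyl 2-[4-bromo-2-(methoxymethoxy)phenoxy]acetate; 8 3,4-bis[(tert-butyldimethylsilyl)oxy]benzaldehyde
Product: 9 methyl 2-[4-bromo-2-(methoxymethoxy)phenoxy]-3-{3,4-bis[(tert-butyldimethylsilyl)oxy]phenyl}-3-hydroxypropanoate (racemic mixture of diastereomers)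
Conditions: LDA (1.1 equiv), THF, −78 °C; then 8; AcOH quench at −78 °C
Reagents that add atoms: none
Why: aldol addition of the lithium enolate of an α-aryloxy ester to an aromatic aldehyde at low temperature is the established entry to β-hydroxy-α-aryloxy esters (β-O-4 lignin models); the two new stereocentres form without control and are removed in step 6.

Step 6
Reactants: 9 methyl 2-[4-bromo-2-(methoxymethoxy)phenoxy]-3-{3,4-bis[(tert-butyldimethylsilyl)oxy]phenyl}-3-hydroxypropanoate
Product: 11 methyl (Z)-2-[4-bromo-2-(methoxymethoxy)phenoxy]-3-{3,4-bis[(tert-butyldimethylsilyl)oxy]phenyl}prop-2-enoate, via mesylate 10 (not isolated)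
Conditions: MsCl (1.5 equiv), Et3N (3 equiv), CH2Cl2, 0 °C; then DBU (2.5 equiv), 0 °C → rt
Reagents that add atoms: none
Why: mesylation of the benzylic alcohol followed by base-induced E2/E1cB elimination gives the conjugated α-aryloxycinnamate, expected mainly as the Z isomer with the ester trans to the aryl group.

Step 7
Reactants: 11 methyl (Z)-2-[4-bromo-2-(methoxymethoxy)phenoxy]-3-{3,4-bis[(tert-butyldimethylsilyl)oxy]phenyl}prop-2-enoate
Product: 12 (Z)-2-[4-bromo-2-(methoxymethoxy)phenoxy]-3-(3,4-dihydroxyphenyl)prop-2-enoic acid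
Conditions: LiOH·H2O (8 equiv), THF/MeOH/H2O (2:1:1, degassed), Ar, 40 °C; then 1 M HCl to pH 3, 0 °C
Reagents that add atoms: lithium hydroxide, [Li+].[OH-]
Why: hydroxide saponifies the methyl ester (BAc2) and cleaves both aryl silyl ethers in the same flask while the MOM ether is inert to base, and exclusion of oxygen protects the catecholate.

Step 8
Reactants: 12 (Z)-2-[4-bromo-2-(methoxymethoxy)phenoxy]-3-(3,4-dihydroxyphenyl)prop-2-enoic acid
Product: 15 3-[4-bromo-2-(methoxymethoxy)phenoxy]-6,7-dihydroxy-2H-chromen-2-one, via E-acid 13 (not isolated), via E-o-quinone 14 (not isolated)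
Conditions: riboflavin tetraacetate (5 mol%), 450 nm LEDs, NaIO4 (1.05 equiv in H2O, syringe pump over 6 h), MeCN/0.1 M phosphate buffer pH 6 (1:1), 5 mM, Ar, 20 °C; then ascorbic acid, pH 3
Reagents that add atoms: none
Why: Proposed new method: triplet energy transfer from the flavin should equilibrate Z-acid 12 with E-acid 13 while slowly dosed periodate oxidises the catechol to its o-quinone; in E-quinone 14 the cis carboxylate adds to the ring carbon ortho to the side chain and para to the C3 oxygen (conjugate addition to the enone of the C4 carbonyl, 6-exo-trig), which forms O1–C8a and closes the pyranone, and enolisation of the adduct restores the catechol as the 6,7-dihydroxycoumarin. The closest known reactions are the oxidation of cis-caffeic acid to esculetin through its o-quinone (phenol oxidases or chemical oxidants) and the flavin-photocatalysed isomerisation/oxidative cyclisation of cinnamic acids to coumarins; new here are the α-aryloxy substituent and the coupling of a stoichiometric quinone-forming oxidant to the photoequilibrium. The oxidised Z isomer cannot close, but catechol/quinone redox exchange and light should return it to the pool, so both geometries drain to 15. Chemoselectivity is needed for the catechol over the other ring and over the product: the other ring carries only ether oxygens, the oxidant is limited to one equivalent, and any product quinone should be reduced back by unreacted catechol. Regioselectivity for C8a over the carbon between the side chain and the C3 oxygen follows because only the former is the β-carbon of a quinone enone. No stereocentre is formed.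

Step 9
Reactants: 15 3-[4-bromo-2-(methoxymethoxy)phenoxy]-6,7-dihydroxy-2H-chromen-2-one
Product: 16 3-[4-bromo-2-(methoxymethoxy)phenoxy]-6,7-bis(methoxymethoxy)-2H-chromen-2-one
Conditions: MOMCl (3 equiv), i-Pr2NEt (4 equiv), CH2Cl2/DMF, 0 °C → rt, Ar
Reagents that add atoms: chloromethyl methyl ether (MOMCl), COCCl
Why: O-alkylation of the two coumarin phenols gives a catechol-free aryl bromide, so that palladium is not chelated and the ring is not oxidised in the coupling.

Step 10
Reactants: 17 (R)-3-(3,4-dihydroxyphenyl)-2-hydroxypropanoic acid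
Product: 18 tert-butyl (R)-3-(3,4-dihydroxyphenyl)-2-hydroxypropanoate
Conditions: tert-butyl 2,2,2-trichloroacetimidate (2.5 equiv), THF, rt
Reagents that add atoms: tert-butyl 2,2,2-trichloroacetimidate, CC(C)(C)OC(=N)C(Cl)(Cl)Cl
Why: the carboxylic acid protonates the imidate and is tert-butylated through the resulting ion pair without added Lewis acid, conditions under which phenols and the secondary alcohol do not react; the stereocentre is untouched.

Step 11
Reactants: 18 tert-butyl (R)-3-(3,4-dihydroxyphenyl)-2-hydroxypropanoate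
Product: 19 tert-butyl (R)-3-[3,4-bis(methoxymethoxy)phenyl]-2-hydroxypropanoate
Conditions: MOMCl (2.3 equiv), K2CO3 (3 equiv), acetone, 0 °C → rt, Ar
Reagents that add atoms: chloromethyl methyl ether (MOMCl), COCCl
Why: under carbonate only the phenoxides form and are alkylated (Williamson-type MOM protection), which leaves the secondary α-hydroxyl free for acylation.

Step 12
Reactants: 19 tert-butyl (R)-3-[3,4-bis(methoxymethoxy)phenyl]-2-hydroxypropanoate; 20 acryloyl chloride
Product: 21 tert-butyl (R)-2-(acryloyloxy)-3-[3,4-bis(methoxymethoxy)phenyl]propanoate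
Conditions: Et3N (1.5 equiv), CH2Cl2, −20 → 0 °C (BHT, trace)
Reagents that add atoms: none
Why: acylation of the secondary alcohol by the acid chloride under amine base gives the acrylate with retention, since the C–O bond at the stereocentre is not broken.

Step 13
Reactants: 16 3-[4-bromo-2-(methoxymethoxy)phenoxy]-6,7-bis(methoxymethoxy)-2H-chromen-2-one; 21 tert-butyl (R)-2-(acryloyloxy)-3-[3,4-bis(methoxymethoxy)phenyl]propanoate
Product: 22 tert-butyl (R)-3-[3,4-bis(methoxymethoxy)phenyl]-2-{[(E)-3-{4-[(6,7-bis(methoxymethoxy)-2-oxo-2H-chromen-3-yl)oxy]-3-(methoxymethoxy)phenyl}prop-2-enoyl]oxy}propanoate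
Conditions: Pd2(dba)3 (2.5 mol%), [(t-Bu)3PH]BF4 (6 mol%), Cy2NMe (1.5 equiv), 1,4-dioxane, 60 °C
Reagents that add atoms: none
Why: Mizoroki–Heck coupling of the aryl bromide with the monosubstituted acrylate under a bulky electron-rich phosphine at moderate temperature gives the (E)-cinnamate by syn-insertion and syn-β-hydride elimination, and the hindered amine is too weak a base to epimerise the α-acyloxy ester.

Step 14
Reactants: 22 tert-butyl (R)-3-[3,4-bis(methoxymethoxy)phenyl]-2-{[(E)-3-{4-[(6,7-bis(methoxymethoxy)-2-oxo-2H-chromen-3-yl)oxy]-3-(methoxymethoxy)phenyl}prop-2-enoyl]oxy}propanoate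
Product: 23 (R)-3-(3,4-dihydroxyphenyl)-2-{[(E)-3-{4-[(6,7-dihydroxy-2-oxo-2H-chromen-3-yl)oxy]-3-hydroxyphenyl}prop-2-enoyl]oxy}propanoic acid (CNP0318082.1)
Conditions: TFA/CH2Cl2/H2O (10:10:1), 0 °C → rt
Reagents that add atoms: none
Why: acid-catalysed acetal hydrolysis removes the five MOM ethers and AAL1 cleavage removes the tert-butyl ester, whereas the cinnamate ester, the coumarin lactone, the diaryl ether and the stereocentre are stable to aqueous trifluoroacetic acid.

**Compound list**
1 | 4-bromo-2-hydroxybenzaldehyde | O=Cc1ccc(Br)cc1O | starting material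
2 | 4-bromo-2-(methoxymethoxy)benzaldehyde | COCOc1cc(Br)ccc1C=O | intermediate
3 | 4-bromo-2-(methoxymethoxy)phenyl formate | COCOc1cc(Br)ccc1OC=O | intermediate
4 | 4-bromo-2-(methoxymethoxy)phenol | COCOc1cc(Br)ccc1O | intermediate
5 | methyl bromoacetate | COC(=O)CBr | starting material
6 | methyl 2-[4-bromo-2-(methoxymethoxy)phenoxy]acetate | COCOc1cc(Br)ccc1OCC(=O)OC | intermediate
7 | 3,4-dihydroxybenzaldehyde | O=Cc1ccc(O)c(O)c1 | starting material
8 | 3,4-bis[(tert-butyldimethylsilyl)oxy]benzaldehyde | O=Cc1ccc(O[Si](C)(C)C(C)(C)C)c(O[Si](C)(C)C(C)(C)C)c1 | intermediate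
9 | methyl 2-[4-bromo-2-(methoxymethoxy)phenoxy]-3-{3,4-bis[(tert-butyldimethylsilyl)oxy]phenyl}-3-hydroxypropanoate (racemic, diastereomer mixture) | COC(=O)C(Oc1ccc(Br)cc1OCOC)C(O)c1ccc(O[Si](C)(C)C(C)(C)C)c(O[Si](C)(C)C(C)(C)C)c1 | intermediate
10 | methyl 2-[4-bromo-2-(methoxymethoxy)phenoxy]-3-{3,4-bis[(tert-butyldimethylsilyl)oxy]phenyl}-3-(methanesulfonyloxy)propanoate | COC(=O)C(Oc1ccc(Br)cc1OCOC)C(OS(C)(=O)=O)c1ccc(O[Si](C)(C)C(C)(C)C)c(O[Si](C)(C)C(C)(C)C)c1 | intermediate
11 | methyl (Z)-2-[4-bromo-2-(methoxymethoxy)phenoxy]-3-{3,4-bis[(tert-butyldimethylsilyl)oxy]phenyl}prop-2-enoate | COC(=O)/C(Oc1ccc(Br)cc1OCOC)=C/c1ccc(O[Si](C)(C)C(C)(C)C)c(O[Si](C)(C)C(C)(C)C)c1 | intermediate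
12 | (Z)-2-[4-bromo-2-(methoxymethoxy)phenoxy]-3-(3,4-dihydroxyphenyl)prop-2-enoic acid | OC(=O)/C(Oc1ccc(Br)cc1OCOC)=C/c1ccc(O)c(O)c1 | intermediate
13 | (E)-2-[4-bromo-2-(methoxymethoxy)phenoxy]-3-(3,4-dihydroxyphenyl)prop-2-enoic acid | OC(=O)/C(Oc1ccc(Br)cc1OCOC)=C\c1ccc(O)c(O)c1 | intermediate
14 | (E)-2-[4-bromo-2-(methoxymethoxy)phenoxy]-3-(3,4-dioxocyclohexa-1,5-dien-1-yl)prop-2-enoic acid | OC(=O)/C(Oc1ccc(Br)cc1OCOC)=C\C1=CC(=O)C(=O)C=C1 | intermediate
15 | 3-[4-bromo-2-(methoxymethoxy)phenoxy]-6,7-dihydroxy-2H-chromen-2-one | O=c1oc2cc(O)c(O)cc2cc1Oc1ccc(Br)cc1OCOC | intermediate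
16 | 3-[4-bromo-2-(methoxymethoxy)phenoxy]-6,7-bis(methoxymethoxy)-2H-chromen-2-one | O=c1oc2cc(OCOC)c(OCOC)cc2cc1Oc1ccc(Br)cc1OCOC | intermediate
17 | (R)-3-(3,4-dihydroxyphenyl)-2-hydroxypropanoic acid | O[C@H](Cc1ccc(O)c(O)c1)C(=O)O | starting material
18 | tert-butyl (R)-3-(3,4-dihydroxyphenyl)-2-hydroxypropanoate | O[C@H](Cc1ccc(O)c(O)c1)C(=O)OC(C)(C)C | intermediate
19 | tert-butyl (R)-3-[3,4-bis(methoxymethoxy)phenyl]-2-hydroxypropanoate | O[C@H](Cc1ccc(OCOC)c(OCOC)c1)C(=O)OC(C)(C)C | intermediate
20 | acryloyl chloride | C=CC(=O)Cl | starting material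
21 | tert-butyl (R)-2-(acryloyloxy)-3-[3,4-bis(methoxymethoxy)phenyl]propanoate | C=CC(=O)O[C@H](Cc1ccc(OCOC)c(OCOC)c1)C(=O)OC(C)(C)C | intermediate
22 | tert-butyl (R)-3-[3,4-bis(methoxymethoxy)phenyl]-2-{[(E)-3-{4-[(6,7-bis(methoxymethoxy)-2-oxo-2H-chromen-3-yl)oxy]-3-(methoxymethoxy)phenyl}prop-2-enoyl]oxy}propanoate | O=C(/C=C/c1ccc(Oc2cc3cc(OCOC)c(OCOC)cc3oc2=O)c(OCOC)c1)O[C@H](Cc1ccc(OCOC)c(OCOC)c1)C(=O)OC(C)(C)C | intermediate
23 | (R)-3-(3,4-dihydroxyphenyl)-2-{[(E)-3-{4-[(6,7-dihydroxy-2-oxo-2H-chromen-3-yl)oxy]-3-hydroxyphenyl}prop-2-enoyl]oxy}propanoic acid (CNP0318082.1) | O=C(/C=C/c1ccc(Oc2cc3cc(O)c(O)cc3oc2=O)c(O)c1)O[C@H](Cc1ccc(O)c(O)c1)C(=O)O | target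

**Totals**
Total step count: 14.
Longest linear sequence: 10 steps (steps 1, 2, 3, 5, 6, 7, 8, 9, 13, 14).

**Steps most likely to fail**

Step 8 (proposed new method). The quinone may be drained by intermolecular coupling, water addition or over-oxidation of the product before the E-quinone lactonises. Electron-transfer quenching of the flavin triplet by the catechol may also outrun energy transfer, so that the geometry does not equilibrate. The fallback uses known chemistry and closes the pyranone by C3–C4 condensation instead. It sets out from 6, which is saponified (LiOH, THF/H2O, rt) to 2-[4-bromo-2-(methoxymethoxy)phenoxy]acetic acid F1. Commercial 2,4,5-trihydroxybenzaldehyde (O=Cc1cc(O)c(O)cc1O) is alkylated at the 4- and 5-hydroxyls (MOMCl 2.1 equiv, i-Pr2NEt, CH2Cl2, 0 °C; the chelated 2-hydroxyl reacts last) to 2-hydroxy-4,5-bis(methoxymethoxy)benzaldehyde F2. F1 and F2 are then condensed under Perkin–Oglialoro conditions (Ac2O, Et3N, 110 °C: mixed anhydride, O-acylation of the phenol, intramolecular aldol condensation and dehydration), which should give the 3-aryloxycoumarin directly as 16. The route is rejoined at 16 (steps 4–9 fall away).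

Step 13. Oxidative addition into the electron-rich, dioxygenated aryl bromide may be slow, and during the extended heating the acrylate may oligomerise or the α-acyloxy ester centre may erode under amine. The fallback sets out from 16 and keeps the sensitive acrylate away from palladium and base. Suzuki–Miyaura vinylation of 16 (potassium vinyltrifluoroborate, PdCl2(dppf), Et3N, n-PrOH, 90 °C) gives 3-[4-ethenyl-2-(methoxymethoxy)phenoxy]-6,7-bis(methoxymethoxy)-2H-chromen-2-one F3. Olefin cross-metathesis of F3 with acrylate 21 (second-generation Ru isopropoxybenzylidene catalyst, CH2Cl2, 40 °C, neutral) should give the E-cinnamate, returning to the route at 22.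

Step 14. The freed catechol rings may be captured by formaldehyde, methoxymethyl or tert-butyl cations (hydroxymethylation, methylene bridging, C-tert-butylation), and the cinnamate ester may slowly hydrolyse during the long acidolysis needed for six groups. The fallback sets out from 15 and 18 and changes the protecting-group plan, so that only one MOM ether and the tert-butyl ester need acid and the catechols stay capped while cations are present.
- Silylation of 15 (TBSCl, imidazole, DMF) gives 3-[4-bromo-2-(methoxymethoxy)phenoxy]-6,7-bis[(tert-butyldimethylsilyl)oxy]-2H-chromen-2-one F4.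
- Silylation of 18 at the two phenols (TBSCl 2.1 equiv, imidazole, DMF, 0 °C; the hindered α-hydroxyl reacts more slowly) gives tert-butyl (R)-3-{3,4-bis[(tert-butyldimethylsilyl)oxy]phenyl}-2-hydroxypropanoate F5.
- Acylation of F5 with 20 (Et3N, CH2Cl2) gives tert-butyl (R)-2-(acryloyloxy)-3-{3,4-bis[(tert-butyldimethylsilyl)oxy]phenyl}propanoate F6.
- Heck coupling of F4 with F6 under the conditions of step 13 gives the tetrasilylated MOM ether tert-butyl ester of the target F7.
- Brief TFA/CH2Cl2/H2O treatment at 0 °C removes the single MOM ether and the tert-butyl ester to give the tetrakis(tert-butyldimethylsilyl) ether of the target F8.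
- Et3N·3HF in THF at rt cleaves the four aryl silyl ethers under non-basic conditions and returns to the route at 23.

**Further compounds**
F1 | step 8 | 2-[4-bromo-2-(methoxymethoxy)phenoxy]acetic acid | COCOc1cc(Br)ccc1OCC(=O)O
F2 | step 8 | 2-hydroxy-4,5-bis(methoxymethoxy)benzaldehyde | COCOc1cc(O)c(C=O)cc1OCOC
F3 | step 13 | 3-[4-ethenyl-2-(methoxymethoxy)phenoxy]-6,7-bis(methoxymethoxy)-2H-chromen-2-one | C=Cc1ccc(Oc2cc3cc(OCOC)c(OCOC)cc3oc2=O)c(OCOC)c1
F4 | step 14 | 3-[4-bromo-2-(methoxymethoxy)phenoxy]-6,7-bis[(tert-butyldimethylsilyl)oxy]-2H-chromen-2-one | O=c1oc2cc(O[Si](C)(C)C(C)(C)C)c(O[Si](C)(C)C(C)(C)C)cc2cc1Oc1ccc(Br)cc1OCOC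
F5 | step 14 | tert-butyl (R)-3-{3,4-bis[(tert-butyldimethylsilyl)oxy]phenyl}-2-hydroxypropanoate | O[C@H](Cc1ccc(O[Si](C)(C)C(C)(C)C)c(O[Si](C)(C)C(C)(C)C)c1)C(=O)OC(C)(C)C
F6 | step 14 | tert-butyl (R)-2-(acryloyloxy)-3-{3,4-bis[(tert-butyldimethylsilyl)oxy]phenyl}propanoate | C=CC(=O)O[C@H](Cc1ccc(O[Si](C)(C)C(C)(C)C)c(O[Si](C)(C)C(C)(C)C)c1)C(=O)OC(C)(C)C
F7 | step 14 | tert-butyl (R)-3-{3,4-bis[(tert-butyldimethylsilyl)oxy]phenyl}-2-{[(E)-3-{4-[(6,7-bis[(tert-butyldimethylsilyl)oxy]-2-oxo-2H-chromen-3-yl)oxy]-3-(methoxymethoxy)phenyl}prop-2-enoyl]oxy}propanoate | O=C(/C=C/c1ccc(Oc2cc3cc(O[Si](C)(C)C(C)(C)C)c(O[Si](C)(C)C(C)(C)C)cc3oc2=O)c(OCOC)c1)O[C@H](Cc1ccc(O[Si](C)(C)C(C)(C)C)c(O[Si](C)(C)C(C)(C)C)c1)C(=O)OC(C)(C)C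
F8 | step 14 | (R)-3-{3,4-bis[(tert-butyldimethylsilyl)oxy]phenyl}-2-{[(E)-3-{4-[(6,7-bis[(tert-butyldimethylsilyl)oxy]-2-oxo-2H-chromen-3-yl)oxy]-3-hydroxyphenyl}prop-2-enoyl]oxy}propanoic acid | O=C(/C=C/c1ccc(Oc2cc3cc(O[Si](C)(C)C(C)(C)C)c(O[Si](C)(C)C(C)(C)C)cc3oc2=O)c(O)c1)O[C@H](Cc1ccc(O[Si](C)(C)C(C)(C)C)c(O[Si](C)(C)C(C)(C)C)c1)C(=O)O
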